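**Retrosynthetic overview**
Numbering used: ring carbons C1–C10 with the C1=C10 olefin, C4 (bears C15H2OH), C6 (lactone oxygen), C7 (bears C11), C8 (angelate), C10 (bears C14H2OH); lactone carbons C11(=C13H2) and C12(=O).
The lactone O–C6 bond is made last: the α-methylene-γ-butyrolactone arises by ring expansion of a C6–C7–C11 cyclopropane (cyclopropylcarbinyl-to-homoallyl rearrangement with capture by the ester oxygen), which also creates the C11=C13 methylene and passes the cyclopropane configuration on to C6.
Enabling feature: C11 of the three-membered ring carries both the C13 carbinol (leaving group) and the C12 ester, and C6 is the ring carbon remote from the C8 oxygen, so the strained C6–C11 bond is handed over to the ester oxygen.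
The ten-membered carbocycle comes from ring-closing metathesis at C1=C10 on a cyclopropane-fused C8 γ-lactone (a temporary ring that tells the two malonate carbonyls apart); C8–C9 from a catalytic asymmetric allylboration; the cyclopropane (C6, C7) from an organocatalytic Michael-initiated ring closure of an enal with bromomalonate; C4 from an Evans alkylation.
Ring order: cyclopropane, temporary C8 lactone, ten-membered carbocycle, then (after reductive opening of the temporary lactone) the α-methylene-γ-butyrolactone.

Key step: step 18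

Remark: the target is read as the (4R,6R,7S,8R) isomer with a trans ring fusion at C6/C7, a ring-cis C1=C10 olefin and a (Z)-2-methylbut-2-enoate (angelate); compounds 1, 4, 5, 13, 15 and 25 are taken as commercial.

Step 1
Reactants: 1 (E)-4,4-dimethoxybut-2-enal
Product: 2 (E)-4,4-dimethoxybut-2-en-1-ol
Conditions: NaBH4, MeOH, 0 °C
Reagents that add atoms: none
Why: Borohydride 1,2-reduction of the enal carbonyl should leave the dimethyl acetal and the E olefin untouched.

Step 2
Reactants: 2 (E)-4,4-dimethoxybut-2-en-1-ol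
Product: 3 (E)-4-bromo-1,1-dimethoxybut-2-ene
Conditions: CBr4, PPh3, CH2Cl2, 0 °C
Reagents that add atoms: carbon tetrabromide BrC(Br)(Br)Br
Why: The Appel reaction converts the primary allylic alcohol into the bromide under near-neutral conditions that the acetal tolerates.

Step 3
Reactants: 4 hex-5-enoic acid; 5 (S)-4-benzyl-1,3-oxazolidin-2-one
Product: 7 N-(hex-5-enoyl)oxazolidinone, via hex-5-enoic pivalic anhydride 6 (not isolated)
Conditions: pivaloyl chloride, Et3N, THF, −20 °C; then LiCl, 5, −20 °C → rt
Reagents that add atoms: none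
Why: Mixed-anhydride N-acylation of the oxazolidinone in the presence of LiCl is the standard entry to Evans imides.

Step 4
Reactants: 7 N-(hex-5-enoyl)oxazolidinone; 3 (E)-4-bromo-1,1-dimethoxybut-2-ene
Product: 9 C4-alkylated imide, via sodium Z-enolate 8 (not isolated)
Conditions: NaN(SiMe3)2, THF, −78 °C; then 3, −78 → −40 °C
Reagents that add atoms: none
Why: In this Evans asymmetric alkylation the chelated Z-enolate should be attacked by the reactive allylic bromide on the face opposite the benzyl group, which sets C4 as R.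

Step 5
Reactants: 9 C4-alkylated imide
Product: 10 primary alcohol (C15–OH)
Conditions: LiBH4, MeOH (1 equiv), Et2O, 0 °C
Reagents that add atoms: none
Why: Reductive cleavage of the imide with LiBH4 should release the primary alcohol without epimerising C4 and return the auxiliary.

Step 6
Reactants: 10 primary alcohol
Product: 11 TBS ether
Conditions: TBSCl, imidazole, CH2Cl2, rt
Reagents that add atoms: tert-butyldimethylsilyl chloride CC(C)(C)[Si](C)(C)Cl
Why: Standard silylation of the unhindered primary alcohol.

Step 7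
Reactants: 11 TBS ether
Product: 12 (2E,5R)-enal
Conditions: PPTS (cat.), acetone/H2O, rt
Reagents that add atoms: water O
Why: Mild acid hydrolysis of the allylic dimethyl acetal should unmask the conjugated E-enal while the primary TBS ether survives.

Step 8
Reactants: 12 (2E,5R)-enal; 13 dimethyl 2-bromomalonate
Product: 14 trans-formylcyclopropane diester
Conditions: (S)-α,α-diphenylprolinol trimethylsilyl ether (20 mol%), 2,6-lutidine, CH2Cl2, 0 °C → rt
Reagents that add atoms: none
Why: In this iminium/enamine Michael-initiated ring closure the silyl prolinol ether shields one face of the E-iminium, so the bromomalonate should add to C6 from the open face and the enamine then displaces bromide to close the trans cyclopropane, which fixes C6 and C7 under catalyst control.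

Step 9
Reactants: 15 2-methylidenepropane-1,3-diol
Product: 16 mono-TBS ether
Conditions: TBSCl (1 equiv), imidazole, THF, 0 °C, 15 in excess
Reagents that add atoms: tert-butyldimethylsilyl chloride CC(C)(C)[Si](C)(C)Cl
Why: Monosilylation of the symmetric diol used in excess should give the mono ether as the main product.

Step 10
Reactants: 16 mono-TBS ether
Product: 17 allylic acetate
Conditions: Ac2O, pyridine, DMAP (cat.), CH2Cl2, rt
Reagents that add atoms: acetic anhydride CC(=O)OC(C)=O
Why: Routine acetylation turns the allylic alcohol into a leaving group for palladium.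

Step 11
Reactants: 17 allylic acetate
Product: 18 2-(silyloxymethyl)allyl pinacolboronate
Conditions: B2pin2, Pd2(dba)3 (cat.), DMSO, 50 °C
Reagents that add atoms: bis(pinacolato)diboron CC1(C)OB(OC1(C)C)B1OC(C)(C)C(C)(C)O1
Why: Miyaura-type palladium-catalysed borylation of the allylic acetate runs through a π-allyl palladium intermediate whose two termini are equivalent, so only one allylboronate can form.

Step 12
Reactants: 14 trans-formylcyclopropane diester; 18 2-(silyloxymethyl)allyl pinacolboronate
Product: 21 cyclopropane-fused γ-lactone ester, via pinacol borate 19 (not isolated), via hydroxy diester 20 (not isolated)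
Conditions: (R)-3,3′-bis(2,4,6-triisopropylphenyl)-1,1′-binaphthyl-2,2′-diyl hydrogen phosphate (5 mol%), 4 Å MS, toluene, −30 °C; then MeOH; then DBU (cat.), toluene, 40 °C
Reagents that add atoms: none
Why: Chiral phosphoric acid-catalysed allylboration through a closed chair transition state should deliver the allyl group to the Re face of the aldehyde under catalyst control to set C8 as R, and the new hydroxyl can lactonise only onto the cis ester, which tells the two malonate carbonyls apart.

Step 13
Reactants: 21 cyclopropane-fused γ-lactone ester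
Product: 22 macrocyclic lactone ester
Conditions: second-generation Hoveyda–Grubbs catalyst RuCl2(H2IMes)(=CH-C6H4-2-OiPr) (10 mol%), 1,4-benzoquinone (cat.), toluene (1 mM), 80 °C
Reagents that add atoms: none
Why: Ring-closing metathesis should close the ten-membered ring because the rigid bicyclic lactone holds the C9 and C5 chains on the same side, ring strain permits only the ring-cis trisubstituted olefin, and loss of ethene drives the reaction.

Step 14
Reactants: 22 macrocyclic lactone ester
Product: 23 diol ester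
Conditions: NaBH4, EtOH, 0 °C → rt
Reagents that add atoms: none
Why: Borohydride should reduce the strained γ-lactone chemoselectively in the presence of the hindered methyl ester on the same cyclopropane carbon (a selectivity known for cyclopropane-fused lactone esters), turning the former lactone carbonyl into C13H2OH and freeing 8-OH.

Step 15
Reactants: 23 diol ester
Product: 24 primary TES ether
Conditions: TESCl, imidazole, CH2Cl2, −20 °C
Reagents that add atoms: chlorotriethylsilane CC[Si](Cl)(CC)CC
Why: The primary alcohol should be silylated selectively over the hindered secondary cyclopropyl carbinol at low temperature.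

Step 16
Reactants: 24 primary TES ether; 25 angelic acid
Product: 27 C8 angelate, via angelic 2,4,6-trichlorobenzoic anhydride 26 (not isolated)
Conditions: 25, 2,4,6-trichlorobenzoyl chloride, Et3N, toluene, rt; then 24, DMAP, toluene, rt → 50 °C
Reagents that add atoms: none
Why: Yamaguchi esterification acylates the secondary alcohol with retention at C8 and is the usual way to install an angelate without Z-to-E isomerisation.

Step 17
Reactants: 27 C8 angelate
Product: 28 cyclopropylcarbinol ester
Conditions: PPTS (cat.), MeOH/CH2Cl2, 0 °C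
Reagents that add atoms: none
Why: Mild acid methanolysis should cleave the primary TES ether much faster than the two primary TBS ethers.

Step 18
Reactants: 28 cyclopropylcarbinol ester
Product: 31 bis-TBS α-methylene lactone, via primary triflate 29 (not isolated), via methoxy oxocarbenium triflate 30 (not isolated)
Conditions: Tf2O, 2,6-di-tert-butyl-4-methylpyridine, CH2Cl2, −78 °C → rt
Reagents that add atoms: none
Why: The primary alcohol is converted into triflate 29, whose ionisation is assisted by the C6–C11 bond of the cyclopropane, and the carbonyl oxygen of the geminal methyl ester captures C6 as that bond breaks and C11=C13 forms, giving oxocarbenium 30, which triflate demethylates to the lactone. The closest known reaction type is the cyclopropylcarbinyl-to-homoallyl rearrangement of 1-(hydroxymethyl)cyclopropane-1-carboxylic acid derivatives to α-methylene-γ-butyrolactones, a relative of the Cloke–Wilson ring expansion. The lactone ring closes by expansion of the three-membered ring to the five-membered ring, a formal 1,3-shift of C6 from C11 to oxygen in which the breaking bond lies inside the new ring. C6 should form with retention, because the oxygen is tethered to C11 and can reach only the face of C6 that C11 leaves, so the trans relationship of C5 and C8 on the cyclopropane becomes the trans ring fusion, while C4, C7 and C8 are not touched. The step needs opening toward C6 and not C7, and capture by the ester and not by the C1=C10 olefin or the angelate carbonyl: the electron-withdrawing acyloxy group on C8 disfavours positive charge at C7, and the ester oxygen sits within bonding distance of C6 so that capture accompanies ring opening.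

Step 19
Reactants: 31 bis-TBS α-methylene lactone
Product: 32 target CNP0262807.1
Conditions: HF·pyridine, pyridine, THF, 0 °C → rt
Reagents that add atoms: none
Why: Buffered HF·pyridine should remove both primary TBS ethers without adding to the α-methylene lactone or isomerising the angelate.

**Compound list**
1 | (E)-4,4-dimethoxybut-2-enal (fumaraldehyde mono(dimethyl acetal)) | COC(OC)/C=C/C=O | starting material
2 | (E)-4,4-dimethoxybut-2-en-1-ol | COC(OC)/C=C/CO | intermediate
3 | (E)-4-bromo-1,1-dimethoxybut-2-ene | COC(OC)/C=C/CBr | intermediate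
4 | hex-5-enoic acid | C=CCCCC(=O)O | starting material
5 | (S)-4-benzyl-1,3-oxazolidin-2-one | O=C1N[C@@H](Cc2ccccc2)CO1 | starting material
6 | hex-5-enoic pivalic anhydride | C=CCCCC(=O)OC(=O)C(C)(C)C | intermediate
7 | (S)-4-benzyl-3-(hex-5-enoyl)-1,3-oxazolidin-2-one | C=CCCCC(=O)N1[C@@H](Cc2ccccc2)COC1=O | intermediate
8 | sodium (Z)-enolate of 7 | C=CCC/C=C(\[O-])N1[C@@H](Cc2ccccc2)COC1=O.[Na+] | intermediate
9 | (S)-4-benzyl-3-[(2R,4E)-2-(but-3-en-1-yl)-6,6-dimethoxyhex-4-enoyl]-1,3-oxazolidin-2-one | COC(OC)/C=C/C[C@H](C(=O)N1[C@@H](Cc2ccccc2)COC1=O)CCC=C | intermediate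
10 | (2R,4E)-2-(but-3-en-1-yl)-6,6-dimethoxyhex-4-en-1-ol | COC(OC)/C=C/C[C@H](CO)CCC=C | intermediate
11 | tert-butyl{[(2R,4E)-2-(but-3-en-1-yl)-6,6-dimethoxyhex-4-en-1-yl]oxy}dimethylsilane | COC(OC)/C=C/C[C@H](CO[Si](C)(C)C(C)(C)C)CCC=C | intermediate
12 | (2E,5R)-5-{[(tert-butyldimethylsilyl)oxy]methyl}nona-2,8-dienal | O=C/C=C/C[C@H](CO[Si](C)(C)C(C)(C)C)CCC=C | intermediate
13 | dimethyl 2-bromomalonate | COC(=O)C(Br)C(=O)OC | starting material
14 | dimethyl (2R,3R)-2-formyl-3-[(2R)-2-{[(tert-butyldimethylsilyl)oxy]methyl}hex-5-en-1-yl]cyclopropane-1,1-dicarboxylate (formyl and alkyl trans) | COC(=O)C1(C(=O)OC)[C@H](C[C@H](CO[Si](C)(C)C(C)(C)C)CCC=C)[C@H]1C=O | intermediate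
15 | 2-methylidenepropane-1,3-diol | C=C(CO)CO | starting material
16 | 2-{[(tert-butyldimethylsilyl)oxy]methyl}prop-2-en-1-ol | C=C(CO)CO[Si](C)(C)C(C)(C)C | intermediate
17 | 2-{[(tert-butyldimethylsilyl)oxy]methyl}prop-2-en-1-yl acetate | C=C(COC(C)=O)CO[Si](C)(C)C(C)(C)C | intermediate
18 | tert-butyldimethyl({2-[(4,4,5,5-tetramethyl-1,3,2-dioxaborolan-2-yl)methyl]prop-2-en-1-yl}oxy)silane | C=C(CB1OC(C)(C)C(C)(C)O1)CO[Si](C)(C)C(C)(C)C | intermediate
19 | pinacol borate of 20 (O-boryl at C8) | COC(=O)C1(C(=O)OC)[C@H](C[C@H](CO[Si](C)(C)C(C)(C)C)CCC=C)[C@H]1[C@H](OB2OC(C)(C)C(C)(C)O2)CC(=C)CO[Si](C)(C)C(C)(C)C | intermediate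
20 | dimethyl (2R,3R)-2-[(1R)-1-hydroxy-3-{[(tert-butyldimethylsilyl)oxy]methyl}but-3-en-1-yl]-3-[(2R)-2-{[(tert-butyldimethylsilyl)oxy]methyl}hex-5-en-1-yl]cyclopropane-1,1-dicarboxylate | COC(=O)C1(C(=O)OC)[C@H](C[C@H](CO[Si](C)(C)C(C)(C)C)CCC=C)[C@H]1[C@H](O)CC(=C)CO[Si](C)(C)C(C)(C)C | intermediate
21 | methyl (1S,4R,5R,6R)-4-(2-{[(tert-butyldimethylsilyl)oxy]methyl}prop-2-en-1-yl)-6-[(2R)-2-{[(tert-butyldimethylsilyl)oxy]methyl}hex-5-en-1-yl]-2-oxo-3-oxabicyclo[3.1.0]hexane-1-carboxylate (C4 side chain cis to C6 on the lactone ring) | COC(=O)[C@@]12C(=O)O[C@H](CC(=C)CO[Si](C)(C)C(C)(C)C)[C@@H]1[C@H]2C[C@H](CO[Si](C)(C)C(C)(C)C)CCC=C | intermediate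
22 | macrocyclic lactone ester: ten-membered ring C1–C10 with ring-cis C1=C10, C14H2OTBS on C10, C15H2OTBS on C4, trans cyclopropane C6–C7–C11, γ-lactone C11–C13(=O)–O–C8, CO2Me on C11; (4R,6R,7R,8R,11S) | COC(=O)[C@@]12C(=O)O[C@@H]3C/C(CO[Si](C)(C)C(C)(C)C)=C\CC[C@@H](CO[Si](C)(C)C(C)(C)C)C[C@@H]2[C@H]13 | intermediate
23 | diol ester: as 22 with the lactone reduced to C13H2OH on C11 and free 8-OH; (4R,6R,7R,8R,11R) | OC[C@@]1(C(=O)OC)[C@@H]2C[C@H](CO[Si](C)(C)C(C)(C)C)CC/C=C(/CO[Si](C)(C)C(C)(C)C)C[C@@H](O)[C@@H]12 | intermediate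
24 | 13-O-triethylsilyl ether of 23 | CC[Si](CC)(CC)OC[C@@]1(C(=O)OC)[C@@H]2C[C@H](CO[Si](C)(C)C(C)(C)C)CC/C=C(/CO[Si](C)(C)C(C)(C)C)C[C@@H](O)[C@@H]12 | intermediate
25 | angelic acid, (Z)-2-methylbut-2-enoic acid | C/C=C(/C)C(=O)O | starting material
26 | angelic 2,4,6-trichlorobenzoic anhydride | C/C=C(/C)C(=O)OC(=O)c1c(Cl)cc(Cl)cc1Cl | intermediate
27 | 8-O-angelate of 24 | CC[Si](CC)(CC)OC[C@@]1(C(=O)OC)[C@@H]2C[C@H](CO[Si](C)(C)C(C)(C)C)CC/C=C(/CO[Si](C)(C)C(C)(C)C)C[C@@H](OC(=O)/C(C)=C\C)[C@@H]12 | intermediate
28 | cyclopropylcarbinol ester: C11 bears CH2OH and CO2Me, 8-O-angelate, 14,15-bis-OTBS; (4R,6R,7R,8R,11R) | OC[C@@]1(C(=O)OC)[C@@H]2C[C@H](CO[Si](C)(C)C(C)(C)C)CC/C=C(/CO[Si](C)(C)C(C)(C)C)C[C@@H](OC(=O)/C(C)=C\C)[C@@H]12 | intermediate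
29 | primary triflate of 28 | FC(F)(F)S(=O)(=O)OC[C@@]1(C(=O)OC)[C@@H]2C[C@H](CO[Si](C)(C)C(C)(C)C)CC/C=C(/CO[Si](C)(C)C(C)(C)C)C[C@@H](OC(=O)/C(C)=C\C)[C@@H]12 | intermediate
30 | 2-methoxy-3-methylidene oxocarbenium triflate (O-methylated form of 31) | C=C1C(OC)=[O+][C@@H]2C[C@H](CO[Si](C)(C)C(C)(C)C)CC/C=C(/CO[Si](C)(C)C(C)(C)C)C[C@@H](OC(=O)/C(C)=C\C)[C@@H]12.[O-]S(=O)(=O)C(F)(F)F | intermediate
31 | 14,15-bis-O-TBS ether of the target; (4R,6R,7S,8R) | C=C1C(=O)O[C@@H]2C[C@H](CO[Si](C)(C)C(C)(C)C)CC/C=C(/CO[Si](C)(C)C(C)(C)C)C[C@@H](OC(=O)/C(C)=C\C)[C@@H]12 | intermediate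
32 | CNP0262807.1: trans-fused α-methylene-γ-butyrolactone on the ten-membered ring, 8-O-angelate, C14H2OH and C15H2OH; (4R,6R,7S,8R) | C=C1C(=O)O[C@@H]2C[C@H](CO)CC/C=C(/CO)C[C@@H](OC(=O)/C(C)=C\C)[C@@H]12 | target

**Step count**
Total: 19 steps. Longest linear sequence: 15 steps (steps 1, 2, 4–8, 12–19, from 1).

**Steps most likely to fail**

Step 18. The cyclopropylcarbinyl cation may open toward C7, the positive charge at C6 may be captured across the ring by the C1=C10 olefin, or the angelate carbonyl may take part. The fallback replaces ionisation by a nucleophile-driven, stepwise route. It sets out from 28. MsCl and Et3N give the mesylate F1. MgBr2·OEt2 in Et2O/benzene opens the cyclopropane by bromide attack at C6 anti to the C6–C11 bond (a homoallylic rearrangement of the Julia–Johnson type) and gives the C6-inverted bromo acrylate F2. Me3SnOH in 1,2-dichloroethane at 60 °C cleaves the methyl ester to the bromo acid F3. Cs2CO3 in DMF then closes the lactone by SN2 displacement of bromide, a second inversion, and the route comes back at 31.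

Step 13. Oligomerisation may outrun ring closure because the ten-membered ring with a trisubstituted olefin is strained. The fallback closes the ring by a Nozaki–Hiyama–Kishi reaction and sets out from 14. The allylboration protocol of step 12, run with 2-(2-bromoallyl)-4,4,5,5-tetramethyl-1,3,2-dioxaborolane, gives the pinacol borate F4, then the hydroxy diester F5 and, after lactonisation, the bromoallyl lactone F6. The monosubstituted olefin alone is cleaved (OsO4 cat., NaIO4, 2,6-lutidine, dioxane/H2O) to the aldehyde F7. CrCl2 with NiCl2 (cat.) in DMSO/THF at high dilution closes the ring to the exo-methylene allylic alcohol F8, whose two C1 epimers both serve. O3ReOSiPh3-catalysed 1,3-transposition moves the hydroxyl to C14 and the double bond into the ring, giving the primary allylic alcohol F9. TBSCl and imidazole then bring the route back at 22.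

Step 12. Facial selectivity at the aldehyde may be poor if the catalyst and the cyclopropane stereocentres are mismatched. The fallback sets C8 by reagent-controlled ketone reduction and sets out from 14. Uncatalysed addition of 18 (toluene, rt) gives the C8-epimeric borates F10, and methanolysis gives the C8-epimeric alcohols F11. Dess–Martin periodinane with NaHCO3 oxidises them to the cyclopropyl ketone F12. Corey–Bakshi–Shibata reduction with (S)-2-methyl-CBS-oxazaborolidine and catecholborane (toluene, −78 °C) should give 20 alone, the cyclopropyl group acting as the large substituent. DBU-catalysed lactonisation then brings the route back at 21.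

**Further compounds**
F1 | step 18 | 13-O-mesylate of 28 | CS(=O)(=O)OC[C@@]1(C(=O)OC)[C@@H]2C[C@H](CO[Si](C)(C)C(C)(C)C)CC/C=C(/CO[Si](C)(C)C(C)(C)C)C[C@@H](OC(=O)/C(C)=C\C)[C@@H]12
F2 | step 18 | ring-opened methyl acrylate with bromide at C6 (C6 inverted relative to the lactone oxygen of 31) | C=C(C(=O)OC)[C@H]1[C@@H](Br)C[C@H](CO[Si](C)(C)C(C)(C)C)CC/C=C(/CO[Si](C)(C)C(C)(C)C)C[C@H]1OC(=O)/C(C)=C\C
F3 | step 18 | acrylic acid from F2 | C=C(C(=O)O)[C@H]1[C@@H](Br)C[C@H](CO[Si](C)(C)C(C)(C)C)CC/C=C(/CO[Si](C)(C)C(C)(C)C)C[C@H]1OC(=O)/C(C)=C\C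
F4 | step 13 | pinacol borate of F5 | COC(=O)C1(C(=O)OC)[C@H](C[C@H](CO[Si](C)(C)C(C)(C)C)CCC=C)[C@H]1[C@H](OB2OC(C)(C)C(C)(C)O2)CC(Br)=C
F5 | step 13 | hydroxy diester carrying the 2-bromoallyl group on C8 | COC(=O)C1(C(=O)OC)[C@H](C[C@H](CO[Si](C)(C)C(C)(C)C)CCC=C)[C@H]1[C@H](O)CC(Br)=C
F6 | step 13 | cyclopropane-fused γ-lactone ester with 2-bromoallyl side chain | COC(=O)[C@@]12C(=O)O[C@H](CC(Br)=C)[C@@H]1[C@H]2C[C@H](CO[Si](C)(C)C(C)(C)C)CCC=C
F7 | step 13 | C1 aldehyde from F6 | COC(=O)[C@@]12C(=O)O[C@H](CC(Br)=C)[C@@H]1[C@H]2C[C@H](CO[Si](C)(C)C(C)(C)C)CCC=O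
F8 | step 13 | macrocyclic allylic alcohol with 1-OH and exocyclic C10=C14 methylene (C1 epimers) | COC(=O)[C@@]12C(=O)O[C@@H]3CC(=C)C(O)CC[C@@H](CO[Si](C)(C)C(C)(C)C)C[C@@H]2[C@H]13
F9 | step 13 | macrocyclic primary allylic alcohol (14-OH, ring-cis C1=C10) | COC(=O)[C@@]12C(=O)O[C@@H]3C/C(CO)=C\CC[C@@H](CO[Si](C)(C)C(C)(C)C)C[C@@H]2[C@H]13
F10 | step 12 | C8-epimeric pinacol borates (19 and its C8 epimer) | COC(=O)C1(C(=O)OC)[C@H](C[C@H](CO[Si](C)(C)C(C)(C)C)CCC=C)[C@H]1C(OB2OC(C)(C)C(C)(C)O2)CC(=C)CO[Si](C)(C)C(C)(C)C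
F11 | step 12 | C8-epimeric hydroxy diesters (20 and its C8 epimer) | COC(=O)C1(C(=O)OC)[C@H](C[C@H](CO[Si](C)(C)C(C)(C)C)CCC=C)[C@H]1C(O)CC(=C)CO[Si](C)(C)C(C)(C)C
F12 | step 12 | C8 cyclopropyl ketone | COC(=O)C1(C(=O)OC)[C@H](C[C@H](CO[Si](C)(C)C(C)(C)C)CCC=C)[C@H]1C(=O)CC(=C)CO[Si](C)(C)C(C)(C)C
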